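(All runs are simulated for substances that don't exist; the scatter is artificial.)

The isomer of the product reads lower than the target at 8.00 d in the alpha run, and I want that split at the asked time.

| flask | starting material | remark | time |
|---|---|---|---|
| alpha | 0.018 M | the very flask that is asked about, followed so far |  |
| flask | 0.018 M |  | 15 d |

1. target at 15 d, in percent of the starting material charged
2. isomer of the product at 15 d, in percent of the starting material charged

alpha run (percent of the starting material charged)

| time / d | target / % | isomer of the product / % | starting material / % |
|---|---|---|---|
| 1.25 | 18.1 | 1.1 | 0 |
| 2.50 | 55.9 | 4.8 | 0 |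
| 4.00 | 80.2 | 7.7 | 0.2 |
| 5.00 | 86.1 | 9.1 | 1.4 |
| 6.00 | 87.9 | 9.5 | 1.2 |
| 8.00 | 89.8 | 9.6 | 0.2 |

(each reading ± 1 percentage point)

- the numbers in the tables scatter with a standard deviation of 1 percentage point

I follow one molecule through this table. It leaves the starting material, waits somewhere no column reads, then shows up in the target or isomer column.

So I read the rows for two things. The first is the gap, what the three readings leave of the charge. It reads 80.8% at 1.25 d, 11.9% at 4.00 d and 0.400% at 8.00 d, less than the scatter of one reading. So I count the whole charge as arrived by 15 d.

The second is the chance that an arrived molecule stands as isomer. This is the isomer share, [isomer]/([target]+[isomer]), and the rows at 6.00 d and 8.00 d together read 9.71%. The first row says little about it, since its isomer reading is about the size of the scatter.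

My reckoning for 15 d is therefore 90.3% target and 9.71% isomer. The forecast differs slightly, with 90% and 9.8%, and its ground is this: “parallel branches fixing about 90:10”.

    starting material → intermediate A (k = 1.70 h⁻¹)
    intermediate A → intermediate B (k = 0.0460 h⁻¹)
    intermediate B → intermediate C (k = 0.0780 h⁻¹)
    intermediate C → target (k = 0.0460 h⁻¹)
    2 starting material → homo dimer (k = 0.00770 L mol⁻¹ h⁻¹)
    target ⇌ isomer of the product (K = 0.110, k = 0.0600 h⁻¹)

The flask gives 90.1% target and 9.91% isomer at 15 d, an isomer share of 9.91%. The relaxation half-life of target and isomer by their interconversion, 1.14 h, is shorter than 15 d, the setting of thermodynamic control. I put my share to use on the neighbour flask read at 4.0 d. Its 79.3% target, multiplied by the isomer-to-target ratio that my share implies, gives 8.53% isomer, and that flask holds 8.64%.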